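**Route overview**

- Retrosynthesis: the two butyryl C–C bonds on rings B and C are cut first, then the three benzyl ethers of ring C, then ring B itself, at the bond between the carbon carrying the ring C bridge and the neighbouring C–OH carbon.
- This cut is possible because ring B is a benzene-1,3,5-triol. Its alternating C–OH/C pattern is that of a methyl 3,5-dioxohexanoate (C1 ester, C3 and C5 ketones), and both CH2 bridges sit on the ketone α-carbons C4 and C6, so they can be built as chain branches.
- The chain is cut further at C4–C5 (Claisen acylation of a keto ester polyanion by an aryl propanoate) and at the ring A–CH2 bond (Michael addition to a vinyl ketone).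
- Forward: ring A comes from gem-dimethylation of butyrylphloroglucinol and is joined to the five-carbon keto ester. Ring C (bought methylphloroglucinol) is formylated, benzylated and homologated. The halves are joined, ring B is closed last, then debenzylation and twofold butyrylation follow.
- Stereochemistry: the target is achiral. The only sp3 methine on the way (C4 of the open chain) is racemic and disappears when ring B aromatises.

Key step: step 9

Remark: all β-triketone and β-dicarbonyl units are drawn as one tautomer (that of the target SMILES), and the starting materials 1, 3, 4, 9, 13 and 19 are taken as purchasable.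

**Steps**

Step 1
Reactants: 1 1-(2,4,6-trihydroxyphenyl)butan-1-one (butyrylphloroglucinol)
Product: 2 2-butanoyl-3,5-dihydroxy-6,6-dimethylcyclohexa-2,4-dien-1-one (butyrylfilicinic acid, ring A)
Conditions: NaOMe (4 equiv), MeI (2.2 equiv), MeOH, 0 °C to rt
Reagents that add atoms: iodomethane, CI
Why: Alkylative dearomatisation of an acylphloroglucinolate by twofold C-methylation at one ring carbon, favoured because the resulting enolised β-triketone is a stable vinylogous acid that stays deprotonated and resists further methylation.

Step 2
Reactants: 3 2,2-dimethyl-1,3-dioxane-4,6-dione; 4 3-chloropropanoyl chloride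
Product: 6 methyl 5-chloro-3-oxopentanoate, via acylated dioxanedione 5 (not isolated)
Conditions: pyridine (2 equiv), CH2Cl2, 0 °C to rt; then MeOH, reflux
Reagents that add atoms: methanol, CO
Why: C-acylation of the cyclic malonate and methanolysis of the acyl derivative through an α-oxoketene, with loss of acetone and CO2, is the standard β-keto ester synthesis and keeps the primary chloride as a storable mask of the vinyl ketone.

Step 3
Reactants: 2 butyrylfilicinic acid (1.2 equiv); 6 methyl 5-chloro-3-oxopentanoate
Product: 8 methyl 5-(5-butanoyl-2,6-dihydroxy-3,3-dimethyl-4-oxocyclohexa-1,5-dien-1-yl)-3-oxopentanoate (ring A keto ester), via methyl 3-oxopent-4-enoate 7 (not isolated)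
Conditions: Et3N (2.2 equiv), CH2Cl2, 0 °C to rt, slow addition of 6; pH 4 buffer work-up
Reagents that add atoms: none
Why: The amine eliminates HCl from the β-chloro ketone to give the vinyl ketone in the flask and converts 2 into its enolate, whose single free ring carbon adds in a Michael addition; the adduct remains an enolate of a β-triketone, which holds back a second addition and Robinson-type annulation.

Step 4
Reactants: 9 2-methylbenzene-1,3,5-triol (methylphloroglucinol, ring C)
Product: 11 2,4,6-trihydroxy-3-methylbenzaldehyde, via aryl iminium chloride 10 (not isolated)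
Conditions: POCl3 (1.1 equiv), DMF (1.2 equiv), EtOAc, 0 °C to rt; then H2O, 60 °C
Reagents that add atoms: N,N-dimethylformamide, CN(C)C=O; water, O
Why: Vilsmeier–Haack formylation of a highly activated arene whose two free positions are equivalent, so one equivalent of reagent should give a single monoaldehyde; the new carbon is the future B–C bridge.

Step 5
Reactants: 11 2,4,6-trihydroxy-3-methylbenzaldehyde
Product: 12 2,4,6-tris(benzyloxy)-3-methylbenzaldehyde
Conditions: BnBr (3.6 equiv), K2CO3 (4 equiv), DMF, 70 °C
Reagents that add atoms: benzyl bromide, BrCc1ccccc1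
Why: Williamson etherification, in which the formyl group lowers the ring nucleophilicity enough for O-benzylation to win over C-benzylation, while warming overcomes the hydrogen bonding of the two hydroxyls next to the aldehyde.

Step 6
Reactants: 12 2,4,6-tris(benzyloxy)-3-methylbenzaldehyde; 13 methyl (triphenylphosphoranylidene)acetate
Product: 14 methyl (E)-3-[2,4,6-tris(benzyloxy)-3-methylphenyl]prop-2-enoate
Conditions: toluene, 110 °C
Reagents that add atoms: none
Why: Wittig olefination with a stabilised ylide, which tolerates the hindered electron-rich aldehyde at reflux and should give the E-cinnamate (the geometry is removed in the next step).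

Step 7
Reactants: 14 methyl (E)-3-[2,4,6-tris(benzyloxy)-3-methylphenyl]prop-2-enoate
Product: 15 methyl 3-[2,4,6-tris(benzyloxy)-3-methylphenyl]propanoate
Conditions: NaBH4 (3 equiv), NiCl2·6H2O (0.2 equiv), MeOH/THF, 0 °C
Reagents that add atoms: none
Why: Conjugate reduction by nickel boride generated in the flask saturates the cinnamate double bond without hydrogenolysis of aryl benzyl ethers and without touching the ester.

Step 8
Reactants: 8 ring A keto ester (2 equiv); 15 methyl 3-[2,4,6-tris(benzyloxy)-3-methylphenyl]propanoate
Product: 16 methyl 4-[(5-butanoyl-2,6-dihydroxy-3,3-dimethyl-4-oxocyclohexa-1,5-dien-1-yl)methyl]-3,5-dioxo-7-[2,4,6-tris(benzyloxy)-3-methylphenyl]heptanoate (racemic at C4)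
Conditions: LiN(iPr)2 (4.1 equiv per 8), THF, −78 to 0 °C; 15 (0.5 equiv per 8), −78 to 0 °C; AcOH, −78 °C
Reagents that add atoms: none
Why: Crossed Claisen acylation at the γ-carbon of a β-keto ester dianion (here a tetraanion, ring A and the α-methylene being deprotonated first), in which the last-formed and most basic carbon attacks the ester of 15; ring A as its dianion is neither acylated at carbon nor expelled, and the polyanion is used in twofold excess because the acidic C4–H of the product consumes one equivalent, unreacted 8 being recovered.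

Step 9
Reactants: 16 open-chain 3,5-dioxo ester carrying the ring A and ring C arms
Product: 17 2-butanoyl-3,5-dihydroxy-6,6-dimethyl-4-[(2,4,6-trihydroxy-3-{[2,4,6-tris(benzyloxy)-3-methylphenyl]methyl}phenyl)methyl]cyclohexa-2,4-dien-1-one (trimer with ring B formed)
Conditions: NaOMe (3.5 equiv), MeOH, 100 °C (sealed tube); then cold 1 M HCl to pH 3
Reagents that add atoms: none
Why: In hot methanolic methoxide the chain enolates exchange protons, and the minor ketone enolate C5(O−)=C6 attacks the ester carbonyl C1; loss of methoxide gives the 2,4-disubstituted cyclohexane-1,3,5-trione, which tautomerises to the phloroglucinol and is deprotonated, so the closure cannot revert. The closest known reaction is the intramolecular Claisen (Dieckmann-type) condensation of δ-keto esters to cyclohexane-1,3-diones, in its 3,5-dioxoalkanoate-to-phloroglucinol form that copies polyketide folding. Ring B closes in a 6-(enolendo)-exo-trig mode, the new bond running from C6 (the carbon that carries the ring C arm) to C1. No stereocentre is formed, and the racemic C4 methine becomes an aromatic carbon. The step needs carbon over oxygen acylation, secured because closure through the C5 enol oxygen gives a 4-hydroxy-2-pyrone lactone that methoxide reopens to the same chain whereas the aromatic product is a sink, and it needs the ring A bridge to survive, secured by keeping ring A doubly deprotonated so that it cannot leave from the C4 enolate by retro-Michael cleavage. No regiochemical choice arises, because C6 is the only carbon that reaches C1 through a six-membered ring, and ring C, being fully benzylated, offers no phenoxide that could loosen its bridge.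

Step 10
Reactants: 17 benzylated trimer
Product: 18 2-butanoyl-3,5-dihydroxy-6,6-dimethyl-4-({2,4,6-trihydroxy-3-[(2,4,6-trihydroxy-3-methylphenyl)methyl]phenyl}methyl)cyclohexa-2,4-dien-1-one
Conditions: H2 (1 atm), Pd/C (10 %), EtOAc/MeOH, rt
Reagents that add atoms: none
Why: Catalytic hydrogenolysis cleaves the three aryl benzyl ethers under neutral conditions that leave the enolised β-triketone, both diarylmethane-type bridges and the free phloroglucinol ring untouched.

Step 11
Reactants: 18 debenzylated trimer; 19 butanoyl chloride (2.4 equiv)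
Product: 20 2-butanoyl-4-({3-butanoyl-5-[(3-butanoyl-2,4,6-trihydroxy-5-methylphenyl)methyl]-2,4,6-trihydroxyphenyl}methyl)-3,5-dihydroxy-6,6-dimethylcyclohexa-2,4-dien-1-one (CNP0086105.0)
Conditions: TiCl4 (8 equiv), CH2Cl2, 0 °C to rt; 1 M HCl work-up
Reagents that add atoms: none
Why: Friedel–Crafts acylation directed by titanium phenoxides delivers the acyl group to the carbon flanked by two titanated hydroxyls, and rings B and C each have exactly one free carbon, so only the number of acylations has to be controlled; ring A is held as a titanium chelate, any enol butyrate on it is hydrolysed in the acidic work-up, and the low temperature is chosen to spare the methylene bridges.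

**Compound list**

1 | 1-(2,4,6-trihydroxyphenyl)butan-1-one | CCCC(=O)c1c(O)cc(O)cc1O | starting material
2 | 2-butanoyl-3,5-dihydroxy-6,6-dimethylcyclohexa-2,4-dien-1-one (butyrylfilicinic acid) | CCCC(=O)C1=C(O)C=C(O)C(C)(C)C1=O | intermediate
3 | 2,2-dimethyl-1,3-dioxane-4,6-dione | CC1(C)OC(=O)CC(=O)O1 | starting material
4 | 3-chloropropanoyl chloride | ClCCC(Cl)=O | starting material
5 | 5-(3-chloro-1-hydroxypropylidene)-2,2-dimethyl-1,3-dioxane-4,6-dione | CC1(C)OC(=O)C(=C(O)CCCl)C(=O)O1 | intermediate (not isolated)
6 | methyl 5-chloro-3-oxopentanoate | COC(=O)CC(=O)CCCl | intermediate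
7 | methyl 3-oxopent-4-enoate | COC(=O)CC(=O)C=C | intermediate (not isolated)
8 | methyl 5-(5-butanoyl-2,6-dihydroxy-3,3-dimethyl-4-oxocyclohexa-1,5-dien-1-yl)-3-oxopentanoate | CCCC(=O)C1=C(O)C(CCC(=O)CC(=O)OC)=C(O)C(C)(C)C1=O | intermediate
9 | 2-methylbenzene-1,3,5-triol | Cc1c(O)cc(O)cc1O | starting material
10 | N-[(2,4,6-trihydroxy-3-methylphenyl)methylidene]-N-methylmethanaminium chloride | C[N+](C)=Cc1c(O)cc(O)c(C)c1O.[Cl-] | intermediate (not isolated)
11 | 2,4,6-trihydroxy-3-methylbenzaldehyde | Cc1c(O)cc(O)c(C=O)c1O | intermediate
12 | 2,4,6-tris(benzyloxy)-3-methylbenzaldehyde | Cc1c(OCc2ccccc2)cc(OCc2ccccc2)c(C=O)c1OCc1ccccc1 | intermediate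
13 | methyl (triphenylphosphoranylidene)acetate | COC(=O)C=P(c1ccccc1)(c1ccccc1)c1ccccc1 | starting material
14 | methyl (E)-3-[2,4,6-tris(benzyloxy)-3-methylphenyl]prop-2-enoate | COC(=O)/C=C/c1c(OCc2ccccc2)cc(OCc2ccccc2)c(C)c1OCc1ccccc1 | intermediate
15 | methyl 3-[2,4,6-tris(benzyloxy)-3-methylphenyl]propanoate | COC(=O)CCc1c(OCc2ccccc2)cc(OCc2ccccc2)c(C)c1OCc1ccccc1 | intermediate
16 | methyl 4-[(5-butanoyl-2,6-dihydroxy-3,3-dimethyl-4-oxocyclohexa-1,5-dien-1-yl)methyl]-3,5-dioxo-7-[2,4,6-tris(benzyloxy)-3-methylphenyl]heptanoate (racemic) | COC(=O)CC(=O)C(CC1=C(O)C(C)(C)C(=O)C(C(=O)CCC)=C1O)C(=O)CCc1c(OCc2ccccc2)cc(OCc2ccccc2)c(C)c1OCc1ccccc1 | intermediate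
17 | 2-butanoyl-3,5-dihydroxy-6,6-dimethyl-4-[(2,4,6-trihydroxy-3-{[2,4,6-tris(benzyloxy)-3-methylphenyl]methyl}phenyl)methyl]cyclohexa-2,4-dien-1-one | CCCC(=O)C1=C(O)C(Cc2c(O)cc(O)c(Cc3c(OCc4ccccc4)cc(OCc4ccccc4)c(C)c3OCc3ccccc3)c2O)=C(O)C(C)(C)C1=O | intermediate
18 | 2-butanoyl-3,5-dihydroxy-6,6-dimethyl-4-({2,4,6-trihydroxy-3-[(2,4,6-trihydroxy-3-methylphenyl)methyl]phenyl}methyl)cyclohexa-2,4-dien-1-one | CCCC(=O)C1=C(O)C(Cc2c(O)cc(O)c(Cc3c(O)cc(O)c(C)c3O)c2O)=C(O)C(C)(C)C1=O | intermediate
19 | butanoyl chloride | CCCC(Cl)=O | starting material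
20 | CNP0086105.0 | CCCC(=O)C1=C(O)C(Cc2c(O)c(Cc3c(O)c(C)c(O)c(C(=O)CCC)c3O)c(O)c(C(=O)CCC)c2O)=C(O)C(C)(C)C1=O | target

**Step count and risks**

Total step count: 11. Longest linear sequence: 8 steps (9 to 20 through steps 4 to 11).

Steps most likely to fail:

1. Step 9 (ring B closure). The chain may rest as its C2 and C4 enolates, in which C1 is not electrophilic and C6 is not nucleophilic, so closure would be slow. Meanwhile closure through oxygen to the pyrone lactone, methoxide cleavage of the 2-substituted 1,3-diketone (retro-Claisen) and retro-Michael loss of ring A could outrun it. Fallback, setting out from 12 and 2 and returning at 17: ring B is bought instead of built. Aldehyde 12 is reduced with NaBH4 to [2,4,6-tris(benzyloxy)-3-methylphenyl]methanol F1. F1 alkylates an excess of phloroglucinol (benzene-1,3,5-triol, bought) under mild acid catalysis in a Friedel–Crafts benzylation, giving the B–C diarylmethane 2-{[2,4,6-tris(benzyloxy)-3-methylphenyl]methyl}benzene-1,3,5-triol F2. Separately, 2 is aminomethylated with dimethylmethylideneammonium iodide to the Mannich base 2-butanoyl-4-[(dimethylamino)methyl]-3,5-dihydroxy-6,6-dimethylcyclohexa-2,4-dien-1-one F3. Heating F3 with an excess of F2 in dioxane releases the ring A methide, which is trapped by one of the two equivalent free carbons of ring B to give 17.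

2. Step 8 (polyanion acylation). The lithium tetraanion may precipitate, the hindered secondary carbanion may add slowly, and proton transfer from the α-methylene of 15 (ester enolisation) may replace acylation. Fallback, setting out from 15 and 2 and returning at 16: the chain is assembled in the opposite order. The dianion of methyl acetoacetate (NaH, then n-BuLi, THF) is acylated by 15 to give methyl 3,5-dioxo-7-[2,4,6-tris(benzyloxy)-3-methylphenyl]heptanoate F4. Its diketone carbon C4 is aminomethylated with dimethylmethylideneammonium iodide to methyl 4-[(dimethylamino)methyl]-3,5-dioxo-7-[2,4,6-tris(benzyloxy)-3-methylphenyl]heptanoate F5. On warming with the triethylammonium enolate of 2, F5 loses dimethylamine to the 4-methylene diketone and takes up ring A by Michael addition, giving 16.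

3. Step 11 (twofold butyrylation). The Lewis acid may cleave or shift the methylene bridges, may promote cyclodehydration between a ring A enol and a ring B hydroxyl across the bridge to a xanthene-type ether, and the second acylation may stall. Fallback, setting out from 18 and returning at 20: a twofold Houben–Hoesch reaction with butanenitrile, ZnCl2 and HCl in diethyl ether at 0 °C, from which the bis(ketimine) 2-butanoyl-4-({3-butanimidoyl-5-[(3-butanimidoyl-2,4,6-trihydroxy-5-methylphenyl)methyl]-2,4,6-trihydroxyphenyl}methyl)-3,5-dihydroxy-6,6-dimethylcyclohexa-2,4-dien-1-one F6 should separate as its hydrochloride and so escape over-reaction; warming in water hydrolyses F6 to 20.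

Further compounds
F1 | step 9 | [2,4,6-tris(benzyloxy)-3-methylphenyl]methanol | Cc1c(OCc2ccccc2)cc(OCc2ccccc2)c(CO)c1OCc1ccccc1
F2 | step 9 | 2-{[2,4,6-tris(benzyloxy)-3-methylphenyl]methyl}benzene-1,3,5-triol | Cc1c(OCc2ccccc2)cc(OCc2ccccc2)c(Cc2c(O)cc(O)cc2O)c1OCc1ccccc1
F3 | step 9 | 2-butanoyl-4-[(dimethylamino)methyl]-3,5-dihydroxy-6,6-dimethylcyclohexa-2,4-dien-1-one | CCCC(=O)C1=C(O)C(CN(C)C)=C(O)C(C)(C)C1=O
F4 | step 8 | methyl 3,5-dioxo-7-[2,4,6-tris(benzyloxy)-3-methylphenyl]heptanoate | COC(=O)CC(=O)CC(=O)CCc1c(OCc2ccccc2)cc(OCc2ccccc2)c(C)c1OCc1ccccc1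
F5 | step 8 | methyl 4-[(dimethylamino)methyl]-3,5-dioxo-7-[2,4,6-tris(benzyloxy)-3-methylphenyl]heptanoate | COC(=O)CC(=O)C(CN(C)C)C(=O)CCc1c(OCc2ccccc2)cc(OCc2ccccc2)c(C)c1OCc1ccccc1
F6 | step 11 | 2-butanoyl-4-({3-butanimidoyl-5-[(3-butanimidoyl-2,4,6-trihydroxy-5-methylphenyl)methyl]-2,4,6-trihydroxyphenyl}methyl)-3,5-dihydroxy-6,6-dimethylcyclohexa-2,4-dien-1-one | CCCC(=N)c1c(O)c(Cc2c(O)c(C)c(O)c(C(=N)CCC)c2O)c(O)c(CC2=C(O)C(C)(C)C(=O)C(C(=O)CCC)=C2O)c1O
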